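**Retrosynthetic overview**
- Target 10 is traced back, through O-demethylation and quinone reduction, to aryloxyquinone 9.
- 9 is cut at the diaryl ether bond between the ring B oxygen (on C1′) and C6 of ring A: tribromophenol 7 adds to 2,6-dibromo-1,4-benzoquinone 4, and the adduct is reoxidized.
- The strategy rests on ring A being a benzene-1,4-diol whose C4–OH lies between C3–Br and C5–Br, with H on C2 and the aryloxy group on C6. This is the pattern left when an oxygen nucleophile adds to a C–H carbon of symmetric 2,6-dibromoquinone. Ring B is the same dibromohydroquinone core with one more bromine at C6′, next to the ether oxygen.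
- Both partners come from 3,5-dibromo-4-hydroxyphenyl benzoate 2, made from hydroquinone monobenzoate 1. Deacylation and oxidation give 4; methylation, deacylation and one ortho-bromination give 7.
- No ring is built: both benzene rings derive from 1 and are joined once in step 7, with all five bromines already in place. The target has no stereocenter or double-bond geometry, and the ether axis is not expected to be configurationally stable.

Key step: step 7

Remark: hydroquinone 8 first arises in the flask during step 7, where it is oxidized at once to 9; it is isolated only as the product of step 8, hence its lower number.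

**Route**

Step 1
Reactants: 1 4-hydroxyphenyl benzoate (hydroquinone monobenzoate)
Product: 2 3,5-dibromo-4-hydroxyphenyl benzoate
Conditions: Br2 (2.1 equiv), AcOH, rt; aq. Na2S2O3 quench
Reagents that add atoms: bromine, BrBr
Why: Electrophilic aromatic bromination is directed by the free hydroxyl to its two ortho carbons (para carries the deactivating benzoyloxy group), and the dibromide is too deactivated to react further.

Step 2
Reactants: 2 3,5-dibromo-4-hydroxyphenyl benzoate
Product: 3 2,6-dibromobenzene-1,4-diol (2,6-dibromohydroquinone)
Conditions: HCl (1.25 M in MeOH), reflux, Ar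
Reagents that add atoms: none
Why: Acid-catalysed transesterification with methanol removes the aryl benzoate and releases the hydroquinone in its neutral form, which is far less prone to air oxidation than its anions.

Step 3
Reactants: 3 2,6-dibromobenzene-1,4-diol
Product: 4 2,6-dibromo-1,4-benzoquinone
Conditions: NaIO4 (1.2 equiv) on wet SiO2, CH2Cl2, rt, dark
Reagents that add atoms: none
Why: Periodate oxidation of a hydroquinone to its quinone is a fast two-electron process, and the heterogeneous medium lets the base- and nucleophile-sensitive quinone be obtained by filtration.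

Step 4
Reactants: 2 3,5-dibromo-4-hydroxyphenyl benzoate
Product: 5 3,5-dibromo-4-methoxyphenyl benzoate
Conditions: MeI (2 equiv), K2CO3 (1.5 equiv), dry acetone, 45 °C
Reagents that add atoms: iodomethane, CI
Why: Williamson O-methylation goes through the carbonate-generated phenoxide of the acidic 2,6-dibromophenol, and the benzoate already sits on the more basic oxygen, so it has no driving force to migrate.

Step 5
Reactants: 5 3,5-dibromo-4-methoxyphenyl benzoate
Product: 6 3,5-dibromo-4-methoxyphenol
Conditions: LiOH·H2O (3 equiv), THF/H2O 3:1, rt; then 1 M HCl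
Reagents that add atoms: none
Why: Saponification of the aryl benzoate should be rapid because the dibromophenoxide is a good leaving group, while the aryl methyl ether and the C–Br bonds are inert to aqueous hydroxide at room temperature.

Step 6
Reactants: 6 3,5-dibromo-4-methoxyphenol
Product: 7 2,3,5-tribromo-4-methoxyphenol
Conditions: NBS (1.0 equiv), dry MeCN, −10 °C → rt, dark
Reagents that add atoms: N-bromosuccinimide, O=C1CCC(=O)N1Br
Why: Electrophilic bromination ortho to the free hydroxyl can give only one monobromide, since the two ortho carbons are equivalent and para is occupied by the methoxy group, and the new bromine slows a second substitution.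

Step 7
Reactants: 4 2,6-dibromo-1,4-benzoquinone; 7 2,3,5-tribromo-4-methoxyphenol
Product: 9 3,5-dibromo-2-(2,3,5-tribromo-4-methoxyphenoxy)-1,4-benzoquinone, via aryloxyhydroquinone 8 (not isolated)
Conditions: 4 (2.5 equiv), powdered KHCO3 (0.3 equiv), MeCN, −20 °C, Ar, dark; 7 in MeCN added over 2 h; then 0 °C; 0.5 M HCl wash; SiO2 chromatography (3 and excess 4 recovered, 3 returned to step 3)
Reagents that add atoms: none
Why: The phenoxide of 7, kept at low concentration by the weak base, adds through oxygen to C3 of quinone 4 (the hydrogen-bearing carbon β to the C1 carbonyl); the enolate re-aromatizes by a proton shift to hydroquinone 8, and a second molecule of 4 oxidizes 8 to quinone 9 while being reduced to 3, whose acidity is expected to be close to that of 7 so that the base turns over. The closest known reaction type is the oxidative conjugate addition (Michael addition, then reoxidation) of aryloxides, thiols and hydrogen halides to the unsubstituted carbon of halogenated benzoquinones. The step forms only the bond between the ring B oxygen on C1′ and C6 of ring A; no ring closes and no stereocenter arises. It needs attack at the C–H carbon and not addition–elimination at a C–Br carbon, which is expected because the C1 carbonyl is activated inductively by its two α-bromines, whereas each bromine is a vinylogous donor to the C4 carbonyl and so deactivates the carbon that carries it. It also needs O- and not C-attack by the phenol, favoured by the three deactivating bromines and the para methoxy group of 7, and a single addition, favoured by slow addition into excess 4 and by the aryloxy group of 9 donating into the carbonyl that activates its last C–H carbon. Aromatization followed by oxidation makes the otherwise reversible oxa-Michael addition irreversible, and the methyl ether keeps ring B out of the quinone–hydroquinone redox exchange.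

Step 8
Reactants: 9 3,5-dibromo-2-(2,3,5-tribromo-4-methoxyphenoxy)-1,4-benzoquinone
Product: 8 3,5-dibromo-2-(2,3,5-tribromo-4-methoxyphenoxy)benzene-1,4-diol
Conditions: Na2S2O4 (3 equiv), THF/H2O, rt, Ar
Reagents that add atoms: none
Why: Dithionite reduction of a quinone to its hydroquinone is a mild two-electron transfer in water that leaves aryl bromides and the diaryl ether untouched.

Step 9
Reactants: 8 3,5-dibromo-2-(2,3,5-tribromo-4-methoxyphenoxy)benzene-1,4-diol
Product: 10 3,5-dibromo-2-(2,3,5-tribromo-4-hydroxyphenoxy)benzene-1,4-diol (CNP0084224.0)
Conditions: BBr3 (6 equiv), CH2Cl2, −78 °C → rt, Ar; then degassed H2O, 0 °C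
Reagents that add atoms: none
Why: Lewis-acid cleavage of the aryl methyl ether (boron binds the methoxy oxygen, bromide removes the methyl group by SN2) is expected to tolerate the two flanking bromines, and the diaryl ether has no sp3 carbon for bromide to attack.

**Compound list**
1 | 4-hydroxyphenyl benzoate | O=C(Oc1ccc(O)cc1)c1ccccc1 | starting material
2 | 3,5-dibromo-4-hydroxyphenyl benzoate | O=C(Oc1cc(Br)c(O)c(Br)c1)c1ccccc1 | intermediate
3 | 2,6-dibromobenzene-1,4-diol | Oc1cc(Br)c(O)c(Br)c1 | intermediate
4 | 2,6-dibromo-1,4-benzoquinone | O=C1C=C(Br)C(=O)C(Br)=C1 | intermediate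
5 | 3,5-dibromo-4-methoxyphenyl benzoate | COc1c(Br)cc(OC(=O)c2ccccc2)cc1Br | intermediate
6 | 3,5-dibromo-4-methoxyphenol | Oc1cc(Br)c(OC)c(Br)c1 | intermediate
7 | 2,3,5-tribromo-4-methoxyphenol | Oc1cc(Br)c(OC)c(Br)c1Br | intermediate
8 | 3,5-dibromo-2-(2,3,5-tribromo-4-methoxyphenoxy)benzene-1,4-diol | Oc1cc(Br)c(O)c(Br)c1Oc1cc(Br)c(OC)c(Br)c1Br | intermediate
9 | 3,5-dibromo-2-(2,3,5-tribromo-4-methoxyphenoxy)-1,4-benzoquinone | O=C1C=C(Br)C(=O)C(Br)=C1Oc1cc(Br)c(OC)c(Br)c1Br | intermediate
10 | 3,5-dibromo-2-(2,3,5-tribromo-4-hydroxyphenoxy)benzene-1,4-diol | Oc1cc(Br)c(O)c(Br)c1Oc1cc(Br)c(O)c(Br)c1Br | target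

**Step count**
Total: 9 steps. Longest linear sequence: 7 steps (steps 1, 4, 5, 6, 7, 8, 9).

**Steps most likely to fail**

Step 7. The hindered, weakly basic phenoxide may add too slowly. Addition–elimination at a C–Br carbon, addition of the regenerated hydroquinone 3 to 4, or base-induced decay of the quinone could then take over. The fallback forms the ether by metal-free arylation with a diaryliodonium salt; it sets out from 3 and 7 and comes back at 10.
- 3 would be bis-methylated (MeI, K2CO3, acetone) to 1,3-dibromo-2,5-dimethoxybenzene F1.
- F1 would be iodinated at one of its two equivalent C–H carbons (NIS, cat. TfOH, MeCN) to 1,3-dibromo-4-iodo-2,5-dimethoxybenzene F2.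
- F2 would be oxidized with mCPBA and TsOH·H2O and then treated with 1,3,5-trimethoxybenzene to give (2,4-dibromo-3,6-dimethoxyphenyl)(2,4,6-trimethoxyphenyl)iodonium 4-methylbenzenesulfonate F3.
- Phenol 7 with K2CO3 in MeCN at 40 °C should take over the brominated aryl group of F3 by ligand coupling at trivalent iodine, the trimethoxyphenyl group staying on iodine. This gives 1,3-dibromo-2,5-dimethoxy-4-(2,3,5-tribromo-4-methoxyphenoxy)benzene F4.
- BBr3 in CH2Cl2 would cleave all three methyl ethers of F4 to reach 10.

Step 6. Bromination may run on to the tetrabromide, or the electron-rich methoxyphenol may be oxidized to quinonoid material. The fallback replaces electrophilic substitution by deprotonative metalation, which can install only one bromine per equivalent of base; it sets out from 5 and comes back at 7.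
- 5 would be deprotonated at the C–H between the benzoyloxy group and a bromine with TMPMgCl·LiCl (1.1 equiv, THF, −40 °C, kept cold to suppress acyl migration and aryne formation).
- The arylmagnesium would be quenched with 1,2-dibromo-1,1,2,2-tetrachloroethane to give 2,3,5-tribromo-4-methoxyphenyl benzoate F5.
- Hydrolysis of F5 with LiOH·H2O in THF/H2O would give 7.

Step 9. Cleavage of the doubly ortho-brominated methyl ether may stall once the free hydroxyls have bound boron, and the hydroquinone may be oxidized during the work-up. The fallback carries the hindered oxygen of ring B as an acid-labile methoxymethyl ether; it sets out from 2 and comes back at 10.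
- 2 with MOMCl and iPr2NEt in CH2Cl2 would give 3,5-dibromo-4-(methoxymethoxy)phenyl benzoate F6.
- LiOH·H2O hydrolysis would give 3,5-dibromo-4-(methoxymethoxy)phenol F7.
- NBS in MeCN would give 2,3,5-tribromo-4-(methoxymethoxy)phenol F8.
- Oxidative addition to 4 under the conditions of step 7 would give 3,5-dibromo-2-[2,3,5-tribromo-4-(methoxymethoxy)phenoxy]-1,4-benzoquinone F9.
- Na2S2O4 reduction would give 3,5-dibromo-2-[2,3,5-tribromo-4-(methoxymethoxy)phenoxy]benzene-1,4-diol F10.
- HCl in MeOH under Ar would remove the acetal from F10 and give 10 without any Lewis acid.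

**Further compounds**
F1 | step 7 | 1,3-dibromo-2,5-dimethoxybenzene | COc1cc(Br)c(OC)c(Br)c1
F2 | step 7 | 1,3-dibromo-4-iodo-2,5-dimethoxybenzene | COc1cc(Br)c(OC)c(Br)c1I
F3 | step 7 | (2,4-dibromo-3,6-dimethoxyphenyl)(2,4,6-trimethoxyphenyl)iodonium 4-methylbenzenesulfonate | COc1cc(Br)c(OC)c(Br)c1[I+]c1c(OC)cc(OC)cc1OC.Cc1ccc(cc1)S(=O)(=O)[O-]
F4 | step 7 | 1,3-dibromo-2,5-dimethoxy-4-(2,3,5-tribromo-4-methoxyphenoxy)benzene | COc1cc(Br)c(OC)c(Br)c1Oc1cc(Br)c(OC)c(Br)c1Br
F5 | step 6 | 2,3,5-tribromo-4-methoxyphenyl benzoate | COc1c(Br)cc(OC(=O)c2ccccc2)c(Br)c1Br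
F6 | step 9 | 3,5-dibromo-4-(methoxymethoxy)phenyl benzoate | COCOc1c(Br)cc(OC(=O)c2ccccc2)cc1Br
F7 | step 9 | 3,5-dibromo-4-(methoxymethoxy)phenol | COCOc1c(Br)cc(O)cc1Br
F8 | step 9 | 2,3,5-tribromo-4-(methoxymethoxy)phenol | COCOc1c(Br)cc(O)c(Br)c1Br
F9 | step 9 | 3,5-dibromo-2-[2,3,5-tribromo-4-(methoxymethoxy)phenoxy]-1,4-benzoquinone | COCOc1c(Br)cc(OC2=C(Br)C(=O)C(Br)=CC2=O)c(Br)c1Br
F10 | step 9 | 3,5-dibromo-2-[2,3,5-tribromo-4-(methoxymethoxy)phenoxy]benzene-1,4-diol | COCOc1c(Br)cc(Oc2c(O)cc(Br)c(O)c2Br)c(Br)c1Br
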